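## Retrosynthetic overview

1. The strategy rests on ring C (the cyclohexane). C3' (the CMe2 carbon), C2' (tether-bearing) and C1' (carboxyl-bearing) are contiguous and C1'/C2' are trans, which is the pattern of a [4+2] adduct. Cutting C2'–C3' and C1'–C6' gives 4-methylpenta-1,3-diene and an E fumarate half-ester N-acyloxazolidinone, joined under a chiral copper Lewis acid.
2. The imide carbonyl carbon becomes the first tether carbon (thioester, then aldehyde). Olefination with an acetonyl phosphonate and hydrogenation give a methyl ketone whose carbonyl carbon is C2 of the chromene.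
3. C2 is set by a catalyst-controlled epoxidation of that ketone; inverting hydrolysis, oxidation and alkynylation give the tertiary propargylic alcohol.
4. Ring B (the pyran) is built on bought ring A (3,5-dibromo-4-iodotoluene): C4–C4a by Sonogashira coupling, the Z C3=C4 alkene by semihydrogenation, O1–C8a by palladium-catalysed aryl C–O closure.
5. The remaining bromide at C5 is exchanged for OH and the ester is saponified in the last operation. Ring order: C first, then B onto A.

Key step: step 2

Remark: the ligand enantiomer in step 2 follows from the square-planar chelate model of bis(oxazoline)–copper imide complexes, and the binaphthoxide enantiomer in step 7 is assumed to give the (S)-oxirane; if either sense proves opposite, the mirror-image ligand is used and nothing else changes.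
Remark: 1,3-dibromo-2-iodo-5-methylbenzene is taken as a catalogue compound.

## Route

Step 1
Reactants: 1 monomethyl fumarate; 2 oxazolidin-2-one
Product: 4 methyl (E)-4-oxo-4-(2-oxo-1,3-oxazolidin-3-yl)but-2-enoate, via methyl fumaroyl chloride 3 (not isolated)
Conditions: (COCl)2, DMF (cat.), CH2Cl2, 0 °C to rt; concentrate; then 2, Et3N, LiCl, THF, 0 °C to rt
Reagents that add atoms: none
Why: Acid chloride formation through the chloroiminium catalyst followed by N-acylation of the oxazolidinone should keep the E geometry, because the fumaroyl chloride has no γ-hydrogen from which a ketene could form.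

Step 2
Reactants: 4 methyl (E)-4-oxo-4-(2-oxo-1,3-oxazolidin-3-yl)but-2-enoate; 5 4-methylpenta-1,3-diene
Product: 6 methyl (1S,6R)-5,5-dimethyl-6-(2-oxo-1,3-oxazolidine-3-carbonyl)cyclohex-3-ene-1-carboxylate
Conditions: [Cu((R,R)-t-Bu-box)](SbF6)2 (10 mol %, from CuCl2, AgSbF6 and 2,2'-(propane-2,2-diyl)bis[(4R)-4-tert-butyl-4,5-dihydro-1,3-oxazole]), 5 (5 equiv, freed from 2-methylpenta-1,3-diene), CH2Cl2, −20 °C to rt
Reagents that add atoms: none
Why: The imide binds divalent copper through both carbonyl oxygens in a square-planar chelate, which lowers the LUMO of the fumarate and makes the ester-bearing carbon (β to the imide carbonyl) the most electrophilic site. The unsubstituted CH2 terminus of 5, which has the largest HOMO coefficient, bonds to that carbon (C1'–C6') and the CMe2 terminus bonds to the imide-bearing carbon (C2'–C3'), so ring C closes by [4+2] cycloaddition (Diels–Alder reaction), concerted but asynchronous or, in the limit, stepwise through a tertiary allyl cation and a copper enolate that collapses to the six-membered ring. The closest known reaction type is the bis(oxazoline)–copper-catalysed Diels–Alder reaction of fumaroyl and acryloyl oxazolidinones with acyclic dienes. C1' and C2' are both set by the face of the s-cis chelated dienophile that the tert-butyl group of the (R,R) ligand leaves open, and their trans relationship is carried over from the E alkene. The step needs regioselectivity (one-sided activation at the imide and the donor-substituted diene terminus), trans relative configuration (E geometry, also the more stable outcome of a stepwise closure) and facial selectivity (the ligand). The low s-cis population of the Z-methyl diene is met with the weakly coordinating SbF6 counterion, excess diene and long reaction time.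

Step 3
Reactants: 6 methyl (1S,6R)-5,5-dimethyl-6-(2-oxo-1,3-oxazolidine-3-carbonyl)cyclohex-3-ene-1-carboxylate
Product: 7 methyl (1S,6R)-6-[(ethylsulfanyl)carbonyl]-5,5-dimethylcyclohex-3-ene-1-carboxylate
Conditions: EtSH, n-BuLi, THF, −78 to 0 °C; NH4Cl (aq.)
Reagents that add atoms: ethanethiol, CCS
Why: Lithium ethanethiolate, a soft and weakly basic nucleophile, should attack the exocyclic imide carbonyl (acyl transfer from the oxazolidinone to sulfur) and leave the methyl ester and both α-stereocentres untouched.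

Step 4
Reactants: 7 methyl (1S,6R)-6-[(ethylsulfanyl)carbonyl]-5,5-dimethylcyclohex-3-ene-1-carboxylate
Product: 8 methyl (1S,6R)-6-formyl-5,5-dimethylcyclohex-3-ene-1-carboxylate
Conditions: Et3SiH, Pd/C (10 %), acetone, rt
Reagents that add atoms: none
Why: In the Fukuyama reduction zerovalent palladium inserts into the C–S bond and the silane delivers hydride, which should give the aldehyde without touching the methyl ester and without an alcohol stage that could lactonise; any ring alkene saturated here converges in step 6.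

Step 5
Reactants: 8 methyl (1S,6R)-6-formyl-5,5-dimethylcyclohex-3-ene-1-carboxylate
Product: 9 methyl (1S,6R)-5,5-dimethyl-6-[(1E)-3-oxobut-1-en-1-yl]cyclohex-3-ene-1-carboxylate
Conditions: (MeO)2P(O)CH2C(O)CH3, LiCl, i-Pr2NEt, MeCN, rt
Reagents that add atoms: dimethyl (2-oxopropyl)phosphonate, COP(=O)(OC)CC(C)=O
Why: Horner–Wadsworth–Emmons olefination in its mild LiCl/amine (Masamune–Roush) variant should add the lithium-chelated phosphonate anion to the hindered, epimerisable aldehyde and give the E enone.

Step 6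
Reactants: 9 methyl (1S,6R)-5,5-dimethyl-6-[(1E)-3-oxobut-1-en-1-yl]cyclohex-3-ene-1-carboxylate
Product: 10 methyl (1S,2R)-3,3-dimethyl-2-(3-oxobutyl)cyclohexane-1-carboxylate
Conditions: H2 (1 atm), Pd/C (10 %), EtOAc, rt
Reagents that add atoms: none
Why: Heterogeneous catalytic hydrogenation should saturate the enone C=C and the ring C=C (no new stereocentre arises) while the ketone and the ester remain.

Step 7
Reactants: 10 methyl (1S,2R)-3,3-dimethyl-2-(3-oxobutyl)cyclohexane-1-carboxylate
Product: 11 methyl (1S,2R)-3,3-dimethyl-2-{2-[(2S)-2-methyloxiran-2-yl]ethyl}cyclohexane-1-carboxylate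
Conditions: Me3S(O)I, NaH, THF; then LaLi3[(S)-binaphthoxide]3 (5 mol %), [2,4,6-(MeO)3C6H2]3P=O (5 mol %), MS 5A, THF, rt
Reagents that add atoms: trimethylsulfoxonium iodide, C[S+](C)(C)=O.[I-]
Why: In this catalytic asymmetric Corey–Chaykovsky epoxidation the lanthanum–lithium binaphthoxide complex with the phosphine oxide binds ketone and ylide and delivers CH2 to one carbonyl face, a reaction type established for alkyl methyl ketones, so the future C2 is set by the catalyst and not by the remote ring stereocentres.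

Step 8
Reactants: 11 methyl (1S,2R)-3,3-dimethyl-2-{2-[(2S)-2-methyloxiran-2-yl]ethyl}cyclohexane-1-carboxylate
Product: 12 methyl (1S,2R)-2-[(3R)-3,4-dihydroxy-3-methylbutyl]-3,3-dimethylcyclohexane-1-carboxylate
Conditions: H2SO4 (cat.), 1,4-dioxane/H2O, rt
Reagents that add atoms: water, O
Why: Acid-catalysed hydrolysis of a 2-alkyl-2-methyloxirane proceeds by attack of water at the tertiary carbon in a borderline A-2 opening with inversion, so the (S)-oxirane should give the (R)-diol while dilute acid at room temperature leaves the methyl ester alone.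

Step 9
Reactants: 12 methyl (1S,2R)-2-[(3R)-3,4-dihydroxy-3-methylbutyl]-3,3-dimethylcyclohexane-1-carboxylate
Product: 13 methyl (1S,2R)-2-[(3R)-3-hydroxy-3-methyl-4-oxobutyl]-3,3-dimethylcyclohexane-1-carboxylate
Conditions: SO3·pyridine, DMSO, i-Pr2NEt, CH2Cl2, 0 °C; used crude
Reagents that add atoms: none
Why: Parikh–Doering oxidation should convert only the primary alcohol, since the tertiary alcohol cannot be oxidised and the quaternary α-carbon cannot epimerise.

Step 10
Reactants: 13 methyl (1S,2R)-2-[(3R)-3-hydroxy-3-methyl-4-oxobutyl]-3,3-dimethylcyclohexane-1-carboxylate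
Product: 14 methyl (1S,2R)-2-[(3R)-3-hydroxy-3-methylpent-4-yn-1-yl]-3,3-dimethylcyclohexane-1-carboxylate
Conditions: dimethyl (1-diazo-2-oxopropyl)phosphonate, K2CO3, MeOH, 0 °C to rt
Reagents that add atoms: dimethyl (1-diazo-2-oxopropyl)phosphonate, COP(=O)(OC)C(=[N+]=[N-])C(C)=O
Why: In the Seyferth–Gilbert homologation with the Ohira–Bestmann reagent the diazophosphonate anion freed by methanolysis adds to the aldehyde and the alkylidene carbene rearranges to the terminal alkyne, under conditions mild enough for the methyl ester and the free tertiary alcohol.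

Step 11
Reactants: 14 methyl (1S,2R)-2-[(3R)-3-hydroxy-3-methylpent-4-yn-1-yl]-3,3-dimethylcyclohexane-1-carboxylate; 15 1,3-dibromo-2-iodo-5-methylbenzene
Product: 16 methyl (1S,2R)-2-[(3R)-5-(2,6-dibromo-4-methylphenyl)-3-hydroxy-3-methylpent-4-yn-1-yl]-3,3-dimethylcyclohexane-1-carboxylate
Conditions: PdCl2(PPh3)2 (5 mol %), CuI (10 mol %), Et3N, THF, 40 °C, degassed
Reagents that add atoms: none
Why: In the Sonogashira coupling zerovalent palladium inserts into the C–I bond far faster than into the two flanking C–Br bonds, so the alkyne should be attached only at the iodine-bearing carbon (the future C4a).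

Step 12
Reactants: 16 methyl (1S,2R)-2-[(3R)-5-(2,6-dibromo-4-methylphenyl)-3-hydroxy-3-methylpent-4-yn-1-yl]-3,3-dimethylcyclohexane-1-carboxylate
Product: 17 methyl (1S,2R)-2-[(3R,4Z)-5-(2,6-dibromo-4-methylphenyl)-3-hydroxy-3-methylpent-4-en-1-yl]-3,3-dimethylcyclohexane-1-carboxylate
Conditions: H2 (1 atm), Pd/CaCO3 poisoned with Pb(OAc)2 (Lindlar catalyst), quinoline, EtOAc, rt
Reagents that add atoms: none
Why: Lindlar semihydrogenation adds hydrogen syn on the poisoned surface and should stop at the Z alkene while sparing the aryl bromides.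

Step 13
Reactants: 17 methyl (1S,2R)-2-[(3R,4Z)-5-(2,6-dibromo-4-methylphenyl)-3-hydroxy-3-methylpent-4-en-1-yl]-3,3-dimethylcyclohexane-1-carboxylate
Product: 18 methyl (1S,2R)-2-{2-[(2R)-5-bromo-2,7-dimethyl-2H-chromen-2-yl]ethyl}-3,3-dimethylcyclohexane-1-carboxylate
Conditions: Pd(OAc)2 (5 mol %), 2-(di-tert-butylphosphino)-1,1'-binaphthyl (6 mol %), Cs2CO3, toluene, 80 °C
Reagents that add atoms: none
Why: In this Buchwald–Hartwig-type intramolecular C–O coupling zerovalent palladium inserts into either of the two equivalent C–Br bonds, the tertiary alkoxide (no β-hydrogen) binds and C–O reductive elimination should close ring B, with C2 unchanged because its own C–O bond is never broken.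

Step 14
Reactants: 18 methyl (1S,2R)-2-{2-[(2R)-5-bromo-2,7-dimethyl-2H-chromen-2-yl]ethyl}-3,3-dimethylcyclohexane-1-carboxylate
Product: 20 (1S,2R)-2-{2-[(2R)-5-hydroxy-2,7-dimethyl-2H-chromen-2-yl]ethyl}-3,3-dimethylcyclohexane-1-carboxylic acid (CNP0144010.1), via bromo carboxylate 19 (not isolated)
Conditions: Pd2(dba)3 (2 mol %), t-BuXPhos (8 mol %), KOH (6 equiv), 1,4-dioxane/H2O (1:1), 100 °C, degassed; then 1 M HCl to pH 3–4, 0 °C
Reagents that add atoms: potassium hydroxide, [K+].[OH-]
Why: Palladium-catalysed hydroxylation of the aryl bromide with KOH and a bulky biarylphosphine should give the C5 phenoxide while the same hydroxide saponifies the methyl ester (the trans carboxylate being the stable epimer), and brief cold acidification releases the phenol acid without exposing the chromene to strong acid.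

## Compound list

1 | monomethyl fumarate | COC(=O)/C=C/C(=O)O | starting material
2 | oxazolidin-2-one | O=C1NCCO1 | starting material
3 | methyl (E)-4-chloro-4-oxobut-2-enoate (methyl fumaroyl chloride) | COC(=O)/C=C/C(Cl)=O | intermediate (not isolated)
4 | methyl (E)-4-oxo-4-(2-oxo-1,3-oxazolidin-3-yl)but-2-enoate | COC(=O)/C=C/C(=O)N1CCOC1=O | intermediate
5 | 4-methylpenta-1,3-diene | CC(C)=CC=C | starting material
6 | methyl (1S,6R)-5,5-dimethyl-6-(2-oxo-1,3-oxazolidine-3-carbonyl)cyclohex-3-ene-1-carboxylate | O=C(N1CCOC1=O)[C@@H]1[C@@H](C(=O)OC)CC=CC1(C)C | intermediate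
7 | methyl (1S,6R)-6-[(ethylsulfanyl)carbonyl]-5,5-dimethylcyclohex-3-ene-1-carboxylate | CCSC(=O)[C@@H]1[C@@H](C(=O)OC)CC=CC1(C)C | intermediate
8 | methyl (1S,6R)-6-formyl-5,5-dimethylcyclohex-3-ene-1-carboxylate | O=C[C@@H]1[C@@H](C(=O)OC)CC=CC1(C)C | intermediate
9 | methyl (1S,6R)-5,5-dimethyl-6-[(1E)-3-oxobut-1-en-1-yl]cyclohex-3-ene-1-carboxylate | CC(=O)/C=C/[C@@H]1[C@@H](C(=O)OC)CC=CC1(C)C | intermediate
10 | methyl (1S,2R)-3,3-dimethyl-2-(3-oxobutyl)cyclohexane-1-carboxylate | CC(=O)CC[C@@H]1[C@@H](C(=O)OC)CCCC1(C)C | intermediate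
11 | methyl (1S,2R)-3,3-dimethyl-2-{2-[(2S)-2-methyloxiran-2-yl]ethyl}cyclohexane-1-carboxylate | C[C@]1(CC[C@@H]2[C@@H](C(=O)OC)CCCC2(C)C)CO1 | intermediate
12 | methyl (1S,2R)-2-[(3R)-3,4-dihydroxy-3-methylbutyl]-3,3-dimethylcyclohexane-1-carboxylate | C[C@](O)(CO)CC[C@@H]1[C@@H](C(=O)OC)CCCC1(C)C | intermediate
13 | methyl (1S,2R)-2-[(3R)-3-hydroxy-3-methyl-4-oxobutyl]-3,3-dimethylcyclohexane-1-carboxylate | C[C@](O)(C=O)CC[C@@H]1[C@@H](C(=O)OC)CCCC1(C)C | intermediate
14 | methyl (1S,2R)-2-[(3R)-3-hydroxy-3-methylpent-4-yn-1-yl]-3,3-dimethylcyclohexane-1-carboxylate | C[C@](O)(C#C)CC[C@@H]1[C@@H](C(=O)OC)CCCC1(C)C | intermediate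
15 | 1,3-dibromo-2-iodo-5-methylbenzene (3,5-dibromo-4-iodotoluene) | Cc1cc(Br)c(I)c(Br)c1 | starting material
16 | methyl (1S,2R)-2-[(3R)-5-(2,6-dibromo-4-methylphenyl)-3-hydroxy-3-methylpent-4-yn-1-yl]-3,3-dimethylcyclohexane-1-carboxylate | C[C@](O)(C#Cc1c(Br)cc(C)cc1Br)CC[C@@H]1[C@@H](C(=O)OC)CCCC1(C)C | intermediate
17 | methyl (1S,2R)-2-[(3R,4Z)-5-(2,6-dibromo-4-methylphenyl)-3-hydroxy-3-methylpent-4-en-1-yl]-3,3-dimethylcyclohexane-1-carboxylate | C[C@](O)(/C=C\c1c(Br)cc(C)cc1Br)CC[C@@H]1[C@@H](C(=O)OC)CCCC1(C)C | intermediate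
18 | methyl (1S,2R)-2-{2-[(2R)-5-bromo-2,7-dimethyl-2H-chromen-2-yl]ethyl}-3,3-dimethylcyclohexane-1-carboxylate | Cc1cc(Br)c2c(c1)O[C@](C)(CC[C@@H]1[C@@H](C(=O)OC)CCCC1(C)C)C=C2 | intermediate
19 | potassium (1S,2R)-2-{2-[(2R)-5-bromo-2,7-dimethyl-2H-chromen-2-yl]ethyl}-3,3-dimethylcyclohexane-1-carboxylate | Cc1cc(Br)c2c(c1)O[C@](C)(CC[C@@H]1[C@@H](C(=O)[O-])CCCC1(C)C)C=C2.[K+] | intermediate (not isolated)
20 | (1S,2R)-2-{2-[(2R)-5-hydroxy-2,7-dimethyl-2H-chromen-2-yl]ethyl}-3,3-dimethylcyclohexane-1-carboxylic acid | Cc1cc(O)c2c(c1)O[C@](C)(CC[C@@H]1[C@@H](C(=O)O)CCCC1(C)C)C=C2 | target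

## Step count and risks

Total step count: 14. Longest linear sequence: 14 steps (1 to 20); arene 15 is bought.

The three steps most likely to fail:

Step 2. The cycloaddition may stall because the Z-methyl group keeps the diene out of its s-cis form, while the cationic catalyst oligomerises the diene, the zwitterionic pathway closes to a four-membered ring, or facial selectivity falls below that seen with reactive dienes. The fallback replaces catalyst control by auxiliary control with a stronger, stoichiometric Lewis acid. It sets out from acid chloride 3 (made from 1 as in step 1) and diene 5. Acylation of (4S)-4-benzyl-1,3-oxazolidin-2-one (Et3N, LiCl, THF) gives methyl (E)-4-[(4S)-4-benzyl-2-oxo-1,3-oxazolidin-3-yl]-4-oxobut-2-enoate F1. Its cationic aluminium chelate (Et2AlCl, 1.5 equiv, CH2Cl2, −78 to −30 °C) should add 5 on the face away from the benzyl group, which is the face required, to give methyl (1S,6R)-6-{[(4S)-4-benzyl-2-oxo-1,3-oxazolidin-3-yl]carbonyl}-5,5-dimethylcyclohex-3-ene-1-carboxylate F2. Cleavage with EtSH/n-BuLi as in step 3 removes the auxiliary and the route is rejoined at 7.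

Step 13. The arylpalladium alkoxide may lose the alkenyl group by β-carbon elimination instead of undergoing C–O reductive elimination, the Z alkene may isomerise to the E form that cannot close, or the tertiary alcohol may lactonise onto the ester under the basic, hot conditions. The fallback closes the ring on a saturated tether, the substrate class for which this etherification is best established, and introduces the alkene afterwards. It sets out from 16. Full hydrogenation of the alkyne (H2, PtO2, EtOAc, which spares the aryl bromides) gives methyl (1S,2R)-2-[(3R)-5-(2,6-dibromo-4-methylphenyl)-3-hydroxy-3-methylpentyl]-3,3-dimethylcyclohexane-1-carboxylate F3. The same palladium-catalysed C–O coupling (Pd(OAc)2, 2-(di-tert-butylphosphino)-1,1'-binaphthyl, Cs2CO3, toluene, 80 °C) should give methyl (1S,2R)-2-{2-[(2R)-5-bromo-2,7-dimethyl-3,4-dihydro-2H-chromen-2-yl]ethyl}-3,3-dimethylcyclohexane-1-carboxylate F4. Dehydrogenation with DDQ (1,4-dioxane, reflux; hydride abstraction at the benzylic C4, assisted by O1) installs the C3=C4 alkene and the route is rejoined at 18.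

Step 14. At the hindered, electron-rich aryl bromide, hydrodebromination or arylation of the newly formed phenoxide to a diaryl ether may outrun hydroxide transfer. The fallback goes through a C–B bond. It sets out from 18. Miyaura borylation (B2pin2, PdCl2(dppf), KOAc, 1,4-dioxane, 90 °C) gives methyl (1S,2R)-2-{2-[(2R)-2,7-dimethyl-5-(4,4,5,5-tetramethyl-1,3,2-dioxaborolan-2-yl)-2H-chromen-2-yl]ethyl}-3,3-dimethylcyclohexane-1-carboxylate F5. Oxidation (NaBO3·4H2O, THF/H2O, rt) gives methyl (1S,2R)-2-{2-[(2R)-5-hydroxy-2,7-dimethyl-2H-chromen-2-yl]ethyl}-3,3-dimethylcyclohexane-1-carboxylate F6. Saponification (LiOH, THF/MeOH/H2O, 40 °C, degassed; mild acidification) rejoins the route at 20.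

Further compounds
F1 | step 2 | methyl (E)-4-[(4S)-4-benzyl-2-oxo-1,3-oxazolidin-3-yl]-4-oxobut-2-enoate | COC(=O)/C=C/C(=O)N1[C@@H](Cc2ccccc2)COC1=O
F2 | step 2 | methyl (1S,6R)-6-{[(4S)-4-benzyl-2-oxo-1,3-oxazolidin-3-yl]carbonyl}-5,5-dimethylcyclohex-3-ene-1-carboxylate | O=C([C@@H]1[C@@H](C(=O)OC)CC=CC1(C)C)N1[C@@H](Cc2ccccc2)COC1=O
F3 | step 13 | methyl (1S,2R)-2-[(3R)-5-(2,6-dibromo-4-methylphenyl)-3-hydroxy-3-methylpentyl]-3,3-dimethylcyclohexane-1-carboxylate | C[C@](O)(CCc1c(Br)cc(C)cc1Br)CC[C@@H]1[C@@H](C(=O)OC)CCCC1(C)C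
F4 | step 13 | methyl (1S,2R)-2-{2-[(2R)-5-bromo-2,7-dimethyl-3,4-dihydro-2H-chromen-2-yl]ethyl}-3,3-dimethylcyclohexane-1-carboxylate | Cc1cc(Br)c2c(c1)O[C@](C)(CC[C@@H]1[C@@H](C(=O)OC)CCCC1(C)C)CC2
F5 | step 14 | methyl (1S,2R)-2-{2-[(2R)-2,7-dimethyl-5-(4,4,5,5-tetramethyl-1,3,2-dioxaborolan-2-yl)-2H-chromen-2-yl]ethyl}-3,3-dimethylcyclohexane-1-carboxylate | Cc1cc(B3OC(C)(C)C(C)(C)O3)c2c(c1)O[C@](C)(CC[C@@H]1[C@@H](C(=O)OC)CCCC1(C)C)C=C2
F6 | step 14 | methyl (1S,2R)-2-{2-[(2R)-5-hydroxy-2,7-dimethyl-2H-chromen-2-yl]ethyl}-3,3-dimethylcyclohexane-1-carboxylate | Cc1cc(O)c2c(c1)O[C@](C)(CC[C@@H]1[C@@H](C(=O)OC)CCCC1(C)C)C=C2
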